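Everything rests on cutting the cyclohexene ring at two bonds: C1–C2 (quaternary carbon to the coumarinyl-bearing CH) and the ring alkene C3=C4. The key step exploits that C2–C3 then maps onto a β-coumarinyl vinylphosphonium salt (C2 electrophilic, C3 a latent ylide), C4 with its methyl onto a methyl ketone, and C1 onto the α-carbon of an aldehyde that later becomes the styryl arm. In one operation an amine-catalysed enantioselective Michael addition of 5-oxohexanal to the phosphonium salt forms C1–C2 and sets C2, and the adduct's ylide closes the ring by Wittig olefination (C3=C4). The precursors are an open-chain keto-aldehyde and a vinylphosphonium salt.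

Key step: step 6

Remark: ring atoms are numbered C1 (quaternary) to C6 with the coumarinyl group on C2; the facial sense of the enamine addition in step 6 is assumed to parallel that of aldehyde additions to nitroalkenes, and the (S)-catalyst is taken instead if it does not.

Step 1
Reactants: 1 daphnetin (7,8-dihydroxy-2H-chromen-2-one)
Product: 2 8-hydroxy-7-(methoxymethoxy)-2H-chromen-2-one
Conditions: MOMCl (1.05 equiv), K2CO3 (1.1 equiv), acetone, 0 °C to rt
Reagents that add atoms: chloromethyl methyl ether, COCCl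
Why: Williamson-type O-alkylation in which the 7-OH, the more acidic phenol (vinylogous acid through C4a–C4=C3–C2=O), should be ionised and alkylated before the 8-OH.

Step 2
Reactants: 2 8-hydroxy-7-(methoxymethoxy)-2H-chromen-2-one
Product: 3 8-methoxy-7-(methoxymethoxy)-2H-chromen-2-one
Conditions: MeI, K2CO3, DMF, rt
Reagents that add atoms: iodomethane, CI
Why: Williamson O-methylation of the remaining phenol, with lactone and acetal stable to carbonate at ambient temperature.

Step 3
Reactants: 3 8-methoxy-7-(methoxymethoxy)-2H-chromen-2-one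
Product: 4 3-bromo-8-methoxy-7-(methoxymethoxy)-2H-chromen-2-one
Conditions: NBS, NaHCO3, MeCN, rt, dark
Reagents that add atoms: N-bromosuccinimide, O=C1CCC(=O)N1Br
Why: Electrophilic bromination (addition–elimination) at C3, the nucleophilic terminus of the 7-alkoxystyrene-like π-system, with C8 blocked and the buffer protecting the acetal.

Step 4
Reactants: 4 3-bromo-8-methoxy-7-(methoxymethoxy)-2H-chromen-2-one, 5 triphenyl(vinyl)phosphonium bromide
Product: 6 (E)-{2-[8-methoxy-7-(methoxymethoxy)-2-oxo-2H-chromen-3-yl]ethenyl}triphenylphosphonium bromide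
Conditions: Pd(OAc)2 (5 mol%), P(o-tol)3 (10 mol%), NaOAc, DMF, 100 °C
Reagents that add atoms: none
Why: Mizoroki–Heck reaction in which zerovalent palladium inserts into the C3–Br bond, the coumarinyl group adds to the CH2 terminus of the electron-poor vinyl group, and syn β-hydride elimination should give the (E)-alkene.

Step 5
Reactants: 7 1-methylcyclopentene
Product: 9 5-oxohexanal, via secondary ozonide 8 (not isolated)
Conditions: O3, CH2Cl2, −78 °C; then Me2S, −78 °C to rt
Reagents that add atoms: ozone, [O-][O+]=O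
Why: Ozonolysis (Criegee mechanism) with reductive work-up opens the ring to the keto-aldehyde, which is used freshly.

Step 6
Reactants: 6 (E)-{2-[8-methoxy-7-(methoxymethoxy)-2-oxo-2H-chromen-3-yl]ethenyl}triphenylphosphonium bromide, 9 5-oxohexanal
Product: 12 (1R,2R)-2-[8-methoxy-7-(methoxymethoxy)-2-oxo-2H-chromen-3-yl]-4-methylcyclohex-3-ene-1-carbaldehyde, via phosphonium aldehyde 10 (not isolated), via phosphonium ylide 11 (not isolated)
Conditions: (R)-2-[diphenyl(trimethylsilyloxy)methyl]pyrrolidine (20 mol%), PhCO2H (20 mol%), CH2Cl2, 0 °C to rt; then K2CO3, 18-crown-6, THF (high dilution), 45 °C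
Reagents that add atoms: none
Why: Proposed new method: the amine should condense only with the aldehyde of 9 to give an (E)-enamine that adds through its α-carbon to the β-carbon of the cationic vinylphosphonium salt 6 (Michael addition, C1–C2 bond), and after proton transfer the salt 10 is deprotonated at its P–CH2 group, the most acidic C–H present, to ylide 11, which olefinates the tethered methyl ketone (intramolecular Wittig reaction, C3=C4 bond, Ph3PO lost). The closest known reaction types are the conjugate addition–intramolecular Wittig annulation of keto-substituted carbanions with vinylphosphonium salts and the diarylprolinol silyl ether-catalysed Michael addition of aldehydes to nitroalkenes and vinyl sulfones; new is a vinylphosphonium salt as acceptor in enamine catalysis. The six-membered ring is closed by 6-exo-trig attack of the ylide carbon on the ketone carbonyl through an oxaphosphetane, and the ring alkene can only be cis. The C2 stereocentre is controlled by the catalyst, whose diphenyl(silyloxy)methyl group blocks one enamine face so that the (E)-acceptor is met in the usual synclinal open transition state; the syn adduct would close to the cis aldehyde, which should equilibrate under K2CO3 toward trans-12, and because step 7 rebuilds C1 either epimer serves. The step needs site selectivity for the vinyl β-carbon over C4 of the coumarin (secured by the adjacent positive phosphorus), ketone-over-aldehyde selectivity in the Wittig closure (six- against four-membered ring) and suppression of intermolecular olefination (high dilution in the second stage).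

Step 7
Reactants: 12 (1R,2R)-2-[8-methoxy-7-(methoxymethoxy)-2-oxo-2H-chromen-3-yl]-4-methylcyclohex-3-ene-1-carbaldehyde
Product: 14 (1S,2R)-2-[8-methoxy-7-(methoxymethoxy)-2-oxo-2H-chromen-3-yl]-1,4-dimethylcyclohex-3-ene-1-carbaldehyde, via potassium enolate 13 (not isolated)
Conditions: KN(SiMe3)2, THF, −78 °C; then MeI, −78 to −20 °C
Reagents that add atoms: iodomethane, CI
Why: Enolate C-alkylation in which the exocyclic enolate 13 should be methylated on the ring face anti to the neighbouring C2 coumarinyl group (held pseudo-axial by allylic strain), so the new quaternary C1 carries methyl trans and formyl cis to the aryl group while C2 is not deprotonated.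

Step 8
Reactants: 14 (1S,2R)-2-[8-methoxy-7-(methoxymethoxy)-2-oxo-2H-chromen-3-yl]-1,4-dimethylcyclohex-3-ene-1-carbaldehyde
Product: 15 3-[(1R,6R)-6-ethenyl-3,6-dimethylcyclohex-2-en-1-yl]-8-methoxy-7-(methoxymethoxy)-2H-chromen-2-one
Conditions: Ph3PCH3Br, KOtBu, THF, 0 °C; then 14, 0 °C to rt
Reagents that add atoms: methyltriphenylphosphonium bromide (CH2 source, used as its ylide), C[P+](c1ccccc1)(c1ccccc1)c1ccccc1.[Br-]
Why: Wittig methylenation of the non-enolisable aldehyde, which is far more electrophilic than the lactone, with no stereocentre touched.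

Step 9
Reactants: 15 3-[(1R,6R)-6-ethenyl-3,6-dimethylcyclohex-2-en-1-yl]-8-methoxy-7-(methoxymethoxy)-2H-chromen-2-one, 4 3-bromo-8-methoxy-7-(methoxymethoxy)-2H-chromen-2-one
Product: 16 8-methoxy-3-[(E)-2-{(1R,2R)-2-[8-methoxy-7-(methoxymethoxy)-2-oxo-2H-chromen-3-yl]-1,4-dimethylcyclohex-3-en-1-yl}ethenyl]-7-(methoxymethoxy)-2H-chromen-2-one
Conditions: Pd(OAc)2 (5 mol%), P(o-tol)3 (10 mol%), NaOAc, DMF, 100 °C
Reagents that add atoms: none
Why: Mizoroki–Heck reaction in which the coumarinylpalladium species adds to the terminal carbon of the monosubstituted alkene and, since the quaternary C1 has no hydrogen, syn β-hydride elimination can only give the conjugated (E)-alkene.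

Step 10
Reactants: 16 8-methoxy-3-[(E)-2-{(1R,2R)-2-[8-methoxy-7-(methoxymethoxy)-2-oxo-2H-chromen-3-yl]-1,4-dimethylcyclohex-3-en-1-yl}ethenyl]-7-(methoxymethoxy)-2H-chromen-2-one
Product: 17 7-hydroxy-3-[(E)-2-[(1R,2R)-2-(7-hydroxy-8-methoxy-2-oxo-2H-chromen-3-yl)-1,4-dimethylcyclohex-3-en-1-yl]ethenyl]-8-methoxy-2H-chromen-2-one (CNP0264408.1)
Conditions: HCl (2 M aq), MeOH/THF, 40 °C
Reagents that add atoms: none
Why: Acid-catalysed cleavage of both methoxymethyl acetals (transacetalisation with methanol) frees the phenols under conditions the lactones, the diene and the ring alkene should tolerate.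

Compound list
1 | daphnetin (7,8-dihydroxy-2H-chromen-2-one) | Oc1ccc2ccc(=O)oc2c1O | starting material
2 | 8-hydroxy-7-(methoxymethoxy)-2H-chromen-2-one | COCOc1ccc2ccc(=O)oc2c1O | intermediate
3 | 8-methoxy-7-(methoxymethoxy)-2H-chromen-2-one | COCOc1ccc2ccc(=O)oc2c1OC | intermediate
4 | 3-bromo-8-methoxy-7-(methoxymethoxy)-2H-chromen-2-one | COCOc1ccc2cc(Br)c(=O)oc2c1OC | intermediate
5 | triphenyl(vinyl)phosphonium bromide | C=C[P+](c1ccccc1)(c1ccccc1)c1ccccc1.[Br-] | starting material
6 | (E)-{2-[8-methoxy-7-(methoxymethoxy)-2-oxo-2H-chromen-3-yl]ethenyl}triphenylphosphonium bromide | COCOc1ccc2cc(/C=C/[P+](c3ccccc3)(c3ccccc3)c3ccccc3)c(=O)oc2c1OC.[Br-] | intermediate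
7 | 1-methylcyclopentene | CC1=CCCC1 | starting material
8 | secondary ozonide of 7, 1-methyl-6,7,8-trioxabicyclo[3.2.1]octane (not isolated) | CC12CCCC(OO1)O2 | intermediate
9 | 5-oxohexanal | CC(=O)CCCC=O | intermediate
10 | {(2R,3S)-3-formyl-2-[8-methoxy-7-(methoxymethoxy)-2-oxo-2H-chromen-3-yl]-6-oxoheptyl}triphenylphosphonium bromide (not isolated) | O=C[C@@H](CCC(C)=O)[C@H](c1cc2ccc(OCOC)c(OC)c2oc1=O)C[P+](c1ccccc1)(c1ccccc1)c1ccccc1.[Br-] | intermediate
11 | (2S)-2-{(1R)-1-[8-methoxy-7-(methoxymethoxy)-2-oxo-2H-chromen-3-yl]-2-(triphenyl-λ5-phosphanylidene)ethyl}-5-oxohexanal (not isolated) | O=C[C@@H](CCC(C)=O)[C@H](c1cc2ccc(OCOC)c(OC)c2oc1=O)C=P(c1ccccc1)(c1ccccc1)c1ccccc1 | intermediate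
12 | (1R,2R)-2-[8-methoxy-7-(methoxymethoxy)-2-oxo-2H-chromen-3-yl]-4-methylcyclohex-3-ene-1-carbaldehyde | O=C[C@@H]1CCC(C)=C[C@H]1c1cc2ccc(OCOC)c(OC)c2oc1=O | intermediate
13 | potassium (E)-{(2R)-2-[8-methoxy-7-(methoxymethoxy)-2-oxo-2H-chromen-3-yl]-4-methylcyclohex-3-en-1-ylidene}methanolate (not isolated) | [K+].[O-]/C=C1\CCC(C)=C[C@H]1c1cc2ccc(OCOC)c(OC)c2oc1=O | intermediate
14 | (1S,2R)-2-[8-methoxy-7-(methoxymethoxy)-2-oxo-2H-chromen-3-yl]-1,4-dimethylcyclohex-3-ene-1-carbaldehyde | O=C[C@@]1(C)CCC(C)=C[C@H]1c1cc2ccc(OCOC)c(OC)c2oc1=O | intermediate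
15 | 3-[(1R,6R)-6-ethenyl-3,6-dimethylcyclohex-2-en-1-yl]-8-methoxy-7-(methoxymethoxy)-2H-chromen-2-one | C=C[C@@]1(C)CCC(C)=C[C@H]1c1cc2ccc(OCOC)c(OC)c2oc1=O | intermediate
16 | 8-methoxy-3-[(E)-2-{(1R,2R)-2-[8-methoxy-7-(methoxymethoxy)-2-oxo-2H-chromen-3-yl]-1,4-dimethylcyclohex-3-en-1-yl}ethenyl]-7-(methoxymethoxy)-2H-chromen-2-one | COCOc1ccc2cc(/C=C/[C@@]3(C)CCC(C)=C[C@H]3c3cc4ccc(OCOC)c(OC)c4oc3=O)c(=O)oc2c1OC | intermediate
17 | 7-hydroxy-3-[(E)-2-[(1R,2R)-2-(7-hydroxy-8-methoxy-2-oxo-2H-chromen-3-yl)-1,4-dimethylcyclohex-3-en-1-yl]ethenyl]-8-methoxy-2H-chromen-2-one | COc1c(O)ccc2cc(/C=C/[C@@]3(C)CCC(C)=C[C@H]3c3cc4ccc(O)c(OC)c4oc3=O)c(=O)oc12 | target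

Total steps: 10. Longest linear sequence: 9 steps (steps 1–4 and 6–10, from daphnetin).

Steps most likely to fail

Step 6 (proposed new method). The enamine may add to C4 of the coumarin or the catalyst nitrogen may be alkylated instead of C–C bond formation at the vinyl β-carbon. Facial selectivity may be poor, retro-Michael and re-addition under the basic second stage may erode enantiopurity, and the ylide may olefinate an aldehyde of a second molecule. The fallback uses known chemistry and sets out from bromide 4. A Mizoroki–Heck coupling with 2-methylbut-3-en-2-ol (Pd(OAc)2, P(o-tol)3, NaOAc, DMF) should give the allylic alcohol (E)-3-(3-hydroxy-3-methylbut-1-en-1-yl)-8-methoxy-7-(methoxymethoxy)-2H-chromen-2-one F1. Dehydration (MsCl, Et3N) should give the diene (E)-8-methoxy-7-(methoxymethoxy)-3-(3-methylbuta-1,3-dien-1-yl)-2H-chromen-2-one F2. An iminium-catalysed enantioselective Diels–Alder reaction with acrolein follows, using the enantiomer of 5-benzyl-2,2,3-trimethylimidazolidin-4-one hydrochloride that delivers the (2R) configuration, in MeCN/H2O. It should give the endo, ortho adduct, the cis aldehyde (1S,2R)-2-[8-methoxy-7-(methoxymethoxy)-2-oxo-2H-chromen-3-yl]-4-methylcyclohex-3-ene-1-carbaldehyde F3. This C1 epimer of 12 is taken into the conditions of step 7 and comes back to the route at enolate 13.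

Step 4. The vinylphosphonium salt may be lost by attack of acetate or adventitious hydroxide at phosphorus or at the vinyl group in hot DMF, and insertion into a cationic alkene may be slow. The fallback sets out from 4. A Mizoroki–Heck coupling with acrylic acid should give (E)-3-[8-methoxy-7-(methoxymethoxy)-2-oxo-2H-chromen-3-yl]prop-2-enoic acid F4. Hunsdiecker-type bromodecarboxylation (NBS, LiOAc catalytic, MeCN/H2O) should give 3-[(E)-2-bromoethenyl]-8-methoxy-7-(methoxymethoxy)-2H-chromen-2-one F5. Palladium-catalysed C–P coupling of this alkenyl bromide with PPh3 (Pd(OAc)2 catalytic, PhCN, 110 °C) then comes back to the route at 6.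

Step 9. Carbopalladation of the vinyl group next to the quaternary carbon may be slow, so that reduction or homocoupling of 4 takes over. The fallback sets out from aldehyde 14 and bypasses 15. A Takai–Utimoto olefination (CrCl2, LiI, Cl2CHB(pin), THF) should give the alkenylboronate 8-methoxy-7-(methoxymethoxy)-3-{(1R,6R)-3,6-dimethyl-6-[(E)-2-(4,4,5,5-tetramethyl-1,3,2-dioxaborolan-2-yl)ethenyl]cyclohex-2-en-1-yl}-2H-chromen-2-one F6. Suzuki–Miyaura coupling with 4 (Pd(PPh3)4, K3PO4, dioxane/H2O, 80 °C) comes back to the route at 16.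

Further compounds
F1 | step 6 | (E)-3-(3-hydroxy-3-methylbut-1-en-1-yl)-8-methoxy-7-(methoxymethoxy)-2H-chromen-2-one | COCOc1ccc2cc(/C=C/C(C)(C)O)c(=O)oc2c1OC
F2 | step 6 | (E)-8-methoxy-7-(methoxymethoxy)-3-(3-methylbuta-1,3-dien-1-yl)-2H-chromen-2-one | COCOc1ccc2cc(/C=C/C(C)=C)c(=O)oc2c1OC
F3 | step 6 | (1S,2R)-2-[8-methoxy-7-(methoxymethoxy)-2-oxo-2H-chromen-3-yl]-4-methylcyclohex-3-ene-1-carbaldehyde | O=C[C@H]1CCC(C)=C[C@H]1c1cc2ccc(OCOC)c(OC)c2oc1=O
F4 | step 4 | (E)-3-[8-methoxy-7-(methoxymethoxy)-2-oxo-2H-chromen-3-yl]prop-2-enoic acid | COCOc1ccc2cc(/C=C/C(=O)O)c(=O)oc2c1OC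
F5 | step 4 | 3-[(E)-2-bromoethenyl]-8-methoxy-7-(methoxymethoxy)-2H-chromen-2-one | COCOc1ccc2cc(/C=C/Br)c(=O)oc2c1OC
F6 | step 9 | 8-methoxy-7-(methoxymethoxy)-3-{(1R,6R)-3,6-dimethyl-6-[(E)-2-(4,4,5,5-tetramethyl-1,3,2-dioxaborolan-2-yl)ethenyl]cyclohex-2-en-1-yl}-2H-chromen-2-one | CC1(C)OB(/C=C/[C@@]2(C)CCC(C)=C[C@H]2c2cc3ccc(OCOC)c(OC)c3oc2=O)OC1(C)C
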